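Sunday's run shows starting material leaving by two routes, and the readings let us separate them. Here is the full problem.

| setting | Friday's | Sunday's | Tuesday's | east | south | south-east |
|---|---|---|---|---|---|---|
| starting material | 0.25 M | 0.25 M | 0.12 M | 0.25 M | 0.25 M | 0.25 M |
| free catalyst | 13 mol% | 30 mol% | 20 mol% | 20 mol% | 20 mol% | 20 mol% |
| temperature | 0 °C | 35 °C | 0 °C | 35 °C | 65 °C | 5 °C |
| remark | run made earlier | run made earlier | run made earlier |  |  |  |
| time |  |  |  | 12 min | 12 min | 12 min |

- Friday's (time / min: target / %, starting material / %): 3.00: 0, 94.7; 8.00: 0.4, 89.5; 15.0: 1.1, 81.2; 50.0: 4.7, 55.8
- Sunday's (time / min: target / %, starting material / %): 0.833: 7.2, 78.4; 2.50: 15.3, 52.9; 5.00: 23.3, 34.2; 8.00: 27.8, 21.4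
- Tuesday's (time / min: target / %, starting material / %): 5.00: 0, 96.4; 15.0: 1.8, 89.5; 30.0: 3.5, 81.3; 50.0: 4.9, 72.0

(standard deviation of a reading: 0.5 percentage points)

- the best flask by amount of target, in percent of the starting material charged; "all alike" if 1.5 percentage points covers them all (east / south / south-east / all alike)
- amount of target at the end, in percent of the starting material charged, east
- amount of target at the end, in percent of the starting material charged, south
- amount of target at the end, in percent of the starting material charged, south-east

- what was read earlier has a scatter of 0.5 percentage points, one standard deviation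

In Sunday's run, the fractional loss is 0.292 min⁻¹ up to the first reading, with about 89.2% of the charge left on average. Between the last two readings it is 0.156 min⁻¹, with about 27.8% left. We take a catalysed part that stays constant (pseudo-first-order) and a second-order side reaction whose fractional loss falls in step with what is left. A straight line through the two points gives:

side reaction at the full charge = 0.221 min⁻¹

catalysed part = 0.0948 min⁻¹

Their ratio is the crossing fraction, the fraction of the charge left at which the two routes draw equally. It is 42.8% at Sunday's 30 mol%. Scaled with the loading at the same temperature, it becomes 28.6% for east.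

Two extremes bound east. With starting material held at its charge, the catalyst's share of the loss is 22.2%; far below the crossing, that share approaches 100%. The real flask runs from the first towards the second, and by our own reckoning the share (selectivity) summed over the whole fall is:

x ln(1 + 1/x) = 43.0%

So we expect target in east at 12 min to lie below 43.0% of the charge, which is what the catalysed route carries over the whole fall by this reckoning.

The forecast names east as best, with 21.5% (17% to 26%) there, 2% (0% to 12%) in south, where it expects “strongly accelerated decay destroys” the target, and 3.3% (1.8% to 5.2%) in south-east.

East gives 24.2%, south 13.0% and south-east 3.49%, so east is best, and south stands above the forecast's range.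

    target + free catalyst ⇌ isomer of the product + free catalyst, rate k1*[free catalyst]*[target] forward; the back reaction follows from the equilibrium constant (K = 9.90, k = 0.430 L mol⁻¹ min⁻¹, Ea = 55.0 kJ mol⁻¹, ΔH = −7.00 kJ mol⁻¹)
    starting material + free catalyst ⇌ catalyst intermediate (K = 200 L mol⁻¹, k = 1.20 L mol⁻¹ min⁻¹, Ea = 64.0 kJ mol⁻¹, ΔH = −14.0 kJ mol⁻¹)
    2 starting material → self-condensation product (k = 0.450 L mol⁻¹ min⁻¹, Ea = 56.0 kJ mol⁻¹)
    catalyst intermediate → free catalyst + target (k = 18.0 min⁻¹, Ea = 84.0 kJ mol⁻¹)
    (constants at 35 °C)

East holds 32.8% of its starting material at 6.00 min, more than our crossing fraction of 28.6%, and 16.7% at 12.0 min, less than it. In south-east at 5.20 min, the path to self-condensation product uses starting material 4.8 times as fast as the forward step alone to catalyst intermediate. South-east's neighbour charged at 0.10 M keeps the loading and the temperature, and at 12.0 min self-condensation product is 83.4% of what that neighbour has lost, against 82.6% in south-east.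

The data were computed for substances that don't exist; the scatter is artificial.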